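## Retrosynthetic overview

1. The target is robinetinidol-(4α→6)-gallocatechin: an upper 5-deoxy unit (2R,3S,4S; 2,3-trans-3,4-trans) joined from C4 to C6 of a lower (2R,3S)-gallocatechin unit.
2. Last disconnection: one hydrogenolysis removes nine benzyl ethers and a C8 bromine that blocks the competing 4→8 position.
3. Key disconnection: the interflavan C4–C6 bond, made by acid-catalysed Friedel–Crafts alkylation of 8-bromo-penta-O-benzyl-gallocatechin with the C4 cation of a tetra-O-benzyl flavan-3,4-diol; this sets upper C4 trans to the 3-OH.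
4. The electrophile comes from (+)-dihydrorobinetin (benzylation, NaBH4); the nucleophile comes from (+)-gallocatechin (benzylation, NBS).
5. Ring formation: none. Both chroman systems (rings A, B and C of each unit) and four of the five stereocentres are bought with the two flavonoids.

Assumption: (+)-gallocatechin (2R,3S) and (+)-dihydrorobinetin (2R,3R) are taken as commercially available, enantiopure natural products; "upper" and "lower" mean the robinetinidol and gallocatechin units.

## Route

Step 1
Reactants: 1 (+)-gallocatechin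
Product: 2 5,7,3',4',5'-penta-O-benzyl-(+)-gallocatechin (2R,3S; 3-OH free)
Conditions: BnBr (5.5 equiv), K2CO3, DMF, Ar, 0 °C → rt
Reagents that add atoms: benzyl bromide, BrCc1ccccc1
Why: Williamson ether synthesis in which K2CO3 deprotonates only the five phenols and not the secondary C3 alcohol, so BnBr alkylates them by SN2 and the 2R,3S centres are carried through untouched.

Step 2
Reactants: 2 5,7,3',4',5'-penta-O-benzyl-(+)-gallocatechin
Product: 3 8-bromo-5,7,3',4',5'-penta-O-benzyl-(+)-gallocatechin (2R,3S; C6–H free)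
Conditions: NBS (1.0 equiv), CH2Cl2, −78 °C → rt
Reagents that add atoms: N-bromosuccinimide, O=C1CCC(=O)N1Br
Why: Electrophilic aromatic bromination of the phloroglucinol-type ring A, which in 5,7-di-O-alkyl flavan-3-ols takes place at C8 (ortho to the ring oxygen, para to the 5-benzyloxy group), so C6 is left as the only nucleophilic position and no stereocentre is touched.

Step 3
Reactants: 4 (+)-dihydrorobinetin
Product: 5 7,3',4',5'-tetra-O-benzyl-(+)-dihydrorobinetin (2R,3R; 2,3-trans; 3-OH free)
Conditions: BnBr (4.4 equiv), K2CO3, DMF, Ar, rt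
Reagents that add atoms: benzyl bromide, BrCc1ccccc1
Why: Williamson ether synthesis under mild base at room temperature, which alkylates the four phenols while the α-ketol alcohol stays free and the thermodynamically preferred 2,3-trans (2R,3R) arrangement is retained.

Step 4
Reactants: 5 7,3',4',5'-tetra-O-benzyl-(+)-dihydrorobinetin
Product: 6 tetra-O-benzyl-leucorobinetinidin (2R,3S,4R; 2,3-trans-3,4-trans flavan-3,4-diol)
Conditions: NaBH4, THF/MeOH, 0 °C
Reagents that add atoms: none
Why: Borohydride reduction of the C4 ketone with axial hydride delivery on the half-chair that has the 2-aryl and 3-OH groups equatorial, which gives mainly the equatorial 3,4-trans (4R) alcohol; this centre is ionised in step 5, so its configuration is of no consequence.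

Step 5
Reactants: 6 tetra-O-benzyl-leucorobinetinidin; 3 8-bromo-5,7,3',4',5'-penta-O-benzyl-(+)-gallocatechin (2.5 equiv, excess recovered)
Product: 8 8-bromo-nona-O-benzyl-robinetinidol-(4α→6)-gallocatechin (upper 2R,3S,4S; lower 2R,3S; Br on C8 of the lower unit), via benzylic C4 cation 7 (not isolated)
Conditions: TMSOTf (0.2 equiv), 4 Å MS, CH2Cl2, −78 → 0 °C; NaHCO3 quench
Reagents that add atoms: none
Why: SN1-type Friedel–Crafts alkylation in which the acid ionises the para-benzyloxy-stabilised benzylic alcohol, with loss of water, to cation 7, which is captured by C6 of 3 (C8 is blocked by bromine) on the α face anti to the 3-hydroxyl, giving the all-equatorial 3,4-trans (4S) adduct as the major, thermodynamically preferred diastereomer that is separated from the minor 4β epimer by chromatography.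

Step 6
Reactants: 8 8-bromo-nona-O-benzyl-robinetinidol-(4α→6)-gallocatechin
Product: 9 robinetinidol-(4α→6)-gallocatechin (target; upper 2R,3S,4S; lower 2R,3S)
Conditions: H2 (1 atm), Pd(OH)2/C, Et3N (1.5 equiv), THF/MeOH/H2O, rt; filter under Ar, Sephadex LH-20
Reagents that add atoms: none
Why: Catalytic hydrogenolysis cleaves the nine benzyl aryl ethers to phenols and reduces the aryl C–Br bond (Et3N takes up the HBr), while the pyran rings and the aryl–alkyl interflavan bond are inert under these conditions, so all five stereocentres are unchanged.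

## Compound list

1 | (+)-gallocatechin, (2R,3S)-2-(3,4,5-trihydroxyphenyl)chromane-3,5,7-triol | Oc1cc(O)c2C[C@H](O)[C@@H](c3cc(O)c(O)c(O)c3)Oc2c1 | starting material
2 | 5,7,3',4',5'-penta-O-benzyl-(+)-gallocatechin, (2R,3S)-5,7-bis(benzyloxy)-2-[3,4,5-tris(benzyloxy)phenyl]chroman-3-ol | O(Cc1ccccc1)c1cc(OCc2ccccc2)c2C[C@H](O)[C@@H](c3cc(OCc4ccccc4)c(OCc4ccccc4)c(OCc4ccccc4)c3)Oc2c1 | intermediate
3 | 8-bromo-5,7,3',4',5'-penta-O-benzyl-(+)-gallocatechin, (2R,3S)-8-bromo-5,7-bis(benzyloxy)-2-[3,4,5-tris(benzyloxy)phenyl]chroman-3-ol | O(Cc1ccccc1)c1cc(OCc2ccccc2)c2C[C@H](O)[C@@H](c3cc(OCc4ccccc4)c(OCc4ccccc4)c(OCc4ccccc4)c3)Oc2c1Br | intermediate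
4 | (+)-dihydrorobinetin, (2R,3R)-3,7-dihydroxy-2-(3,4,5-trihydroxyphenyl)chroman-4-one (2,3-trans) | Oc1ccc2c(c1)O[C@H](c1cc(O)c(O)c(O)c1)[C@@H](O)C2=O | starting material
5 | 7,3',4',5'-tetra-O-benzyl-(+)-dihydrorobinetin, (2R,3R)-7-benzyloxy-3-hydroxy-2-[3,4,5-tris(benzyloxy)phenyl]chroman-4-one | O(Cc1ccccc1)c1ccc2c(c1)O[C@H](c1cc(OCc3ccccc3)c(OCc3ccccc3)c(OCc3ccccc3)c1)[C@@H](O)C2=O | intermediate
6 | tetra-O-benzyl-leucorobinetinidin, (2R,3S,4R)-7-benzyloxy-2-[3,4,5-tris(benzyloxy)phenyl]chromane-3,4-diol (2,3-trans-3,4-trans) | O(Cc1ccccc1)c1ccc2c(c1)O[C@H](c1cc(OCc3ccccc3)c(OCc3ccccc3)c(OCc3ccccc3)c1)[C@@H](O)[C@@H]2O | intermediate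
7 | benzylic C4 cation, (2R,3S)-7-benzyloxy-3-hydroxy-2-[3,4,5-tris(benzyloxy)phenyl]chroman-4-ylium (O-benzylated para-quinone methide oxocarbenium form) | O(Cc1ccccc1)c1ccc2c(c1)O[C@H](c1cc(OCc3ccccc3)c(OCc3ccccc3)c(OCc3ccccc3)c1)[C@@H](O)[CH+]2 | intermediate
8 | 8-bromo-nona-O-benzyl-robinetinidol-(4α→6)-gallocatechin: C4 of the (2R,3S,4S)-7-benzyloxy-3-hydroxy-2-[3,4,5-tris(benzyloxy)phenyl]chroman-4-yl unit bonded to C6 of the unit of compound 3 (3,4-trans in the upper unit; both 3-OH free) | O(Cc1ccccc1)c1ccc2c(c1)O[C@H](c1cc(OCc3ccccc3)c(OCc3ccccc3)c(OCc3ccccc3)c1)[C@@H](O)[C@@H]2c1c(OCc3ccccc3)c(Br)c2c(c1OCc3ccccc3)C[C@H](O)[C@@H](c1cc(OCc3ccccc3)c(OCc3ccccc3)c(OCc3ccccc3)c1)O2 | intermediate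
9 | robinetinidol-(4α→6)-gallocatechin (CNP0311915.1), (2R,3S,4S)-2-(3,4,5-trihydroxyphenyl)-4-[(2R,3S)-3,5,7-trihydroxy-2-(3,4,5-trihydroxyphenyl)chroman-6-yl]chromane-3,7-diol | Oc1ccc2c(c1)O[C@H](c1cc(O)c(O)c(O)c1)[C@@H](O)[C@@H]2c1c(O)cc2c(c1O)C[C@H](O)[C@@H](c1cc(O)c(O)c(O)c1)O2 | target

## Step count and risks

Total step count: 6. Longest linear sequence: 4 steps (steps 3, 4, 5, 6 from compound 4; equally steps 1, 2, 5, 6 from compound 1).

The three steps most likely to fail:

**Step 3 (benzylation of the base-sensitive α-ketol 4).** The risks are C2/C3 epimerisation through ring opening to the chalcone, air oxidation to the flavonol, and ring contraction. The fallback reverses the order of protection and reduction. It sets out from compound 4, which is reduced first as the free phenol (NaBH4, EtOH/H2O, 0 °C, Ar) to (+)-leucorobinetinidin F1, the (2R,3S,4R)-flavan-3,4-diol, which no longer carries an enolisable carbonyl. Its four phenols are then benzylated (BnBr, K2CO3, acetone, rt), and the fallback comes back to the route at compound 6.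

**Step 5 (interflavan coupling).** The risks are formation of the 4β (3,4-cis) epimer, self-condensation of 6 through its own ring A, and sluggish ionisation of the 5-deoxy benzylic alcohol. The fallback replaces the free diol with a participating-group strategy. It sets out from compound 6, which is acetylated on both hydroxyls (Ac2O, pyridine, DMAP, CH2Cl2) to the 3,4-di-O-acetate F2. TMSOTf (CH2Cl2, −78 °C) ionises the C4 acetate with anchimeric assistance of the 3-acetate to the cis-fused acetoxonium ion F3, which shields the β face. Compound 3 can then attack C4 only from the α face, giving the 3-O-acetyl dimer F4. Methanolysis (K2CO3, MeOH/THF, rt) removes the acetate, and the fallback comes back to the route at compound 8.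

**Step 6 (global hydrogenolysis).** Nine benzyl ethers and an aryl bromide must be cleaved on a molecule whose product is an air-sensitive bis-pyrogallol; the risks are stalled debenzylation, bromide poisoning of the catalyst, and oxidation during isolation. The fallback is a protecting-group-free biomimetic synthesis with no deprotection step. It sets out from compound 4, which NaBH4 reduces to leucorobinetinidin F1 (the diol already met in the first fallback). In 0.1 M aqueous HCl at rt, with an excess of compound 1, this diol ionises to the flavan-4-yl cation F5 (a protonated para-quinone methide), which alkylates ring A of 1. The 4α→6 dimer is a minor product next to the 4→8 isomers, from which it is separated on Sephadex LH-20. That dimer is compound 9 itself, where the fallback rejoins the route.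

## Further compounds

F1 | step 3 | (+)-leucorobinetinidin, (2R,3S,4R)-2-(3,4,5-trihydroxyphenyl)chromane-3,4,7-triol (2,3-trans-3,4-trans) | Oc1ccc2c(c1)O[C@H](c1cc(O)c(O)c(O)c1)[C@@H](O)[C@@H]2O
F2 | step 5 | 3,4-di-O-acetate of compound 6 (2,3-trans-3,4-trans, configuration of 6 retained) | O(Cc1ccccc1)c1ccc2c(c1)O[C@H](c1cc(OCc3ccccc3)c(OCc3ccccc3)c(OCc3ccccc3)c1)[C@@H](OC(C)=O)[C@@H]2OC(C)=O
F3 | step 5 | acetoxonium ion: 2-methyl-1,3-dioxolan-2-ylium ring cis-fused across O3–C3–C4–O on the β face of the tetra-O-benzyl flavan | O(Cc1ccccc1)c1ccc2c(c1)O[C@H](c1cc(OCc4ccccc4)c(OCc4ccccc4)c(OCc4ccccc4)c1)[C@@H](OC(C)=[O+]3)[C@H]23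
F4 | step 5 | 3-O-acetyl derivative of compound 8 (acetate on the upper-unit 3-OH, 4α→6 linkage, lower 3-OH free) | O(Cc1ccccc1)c1ccc2c(c1)O[C@H](c1cc(OCc3ccccc3)c(OCc3ccccc3)c(OCc3ccccc3)c1)[C@@H](OC(C)=O)[C@@H]2c1c(OCc3ccccc3)c(Br)c2c(c1OCc3ccccc3)C[C@H](O)[C@@H](c1cc(OCc3ccccc3)c(OCc3ccccc3)c(OCc3ccccc3)c1)O2
F5 | step 6 | (2R,3S)-3,7-dihydroxy-2-(3,4,5-trihydroxyphenyl)chroman-4-ylium, the C4 cation of leucorobinetinidin (protonated para-quinone methide) | Oc1ccc2c(c1)O[C@H](c1cc(O)c(O)c(O)c1)[C@@H](O)[CH+]2
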